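The readings come from a simulation from invented constants.

The number that matters is the bend in the larch rate: the logarithm of the free monomer fraction falls by 0.412 min⁻¹ early but by 0.280 min⁻¹ late.

the same everywhere: transfer agent 0.156 M; initiator 2.6 mM
- alder: free monomer 0.77 M; temperature 30 °C; run made earlier
- larch: free monomer 1.7 M; temperature 52 °C; run made earlier
- green: free monomer 0.52 M; temperature 20 °C; time 12 min
- violet: free monomer 1.5 M; temperature 60 °C; time 12 min

| run | time / min | monomer in chains / % | free monomer / % |
|---|---|---|---|
| alder | 1.33 | 13.8 | 85.8 |
| alder | 2.50 | 26.2 | 72.7 |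
| alder | 4.00 | 39.3 | 61.1 |
| alder | 5.00 | 46.7 | 53.9 |
| alder | 6.00 | 51.6 | 48.1 |
| alder | 8.00 | 60.3 | 40.7 |
| larch | 0.417 | 16.0 | 83.9 |
| larch | 0.833 | 30.6 | 69.2 |
| larch | 1.33 | 41.1 | 57.6 |
| larch | 1.50 | 45.3 | 54.5 |
| larch | 2.00 | 52.8 | 46.8 |
| larch | 2.50 | 58.1 | 41.2 |

(each reading ± 0.5 percentage points)

- a reading or a percentage of monomer in chains counts all its forms, free or not

1. which one finishes higher in amount of monomer in chains, in percent of the free monomer charged ("neither" within 2 percentage points) (green / violet / neither)
2. amount of monomer in chains at the end, in percent of the free monomer charged, green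
3. amount of monomer in chains at the end, in percent of the free monomer charged, violet

The alder run bends too, from 0.127 min⁻¹ to 0.0936 min⁻¹. I therefore read free monomer as going pseudo-first-order, with a rate that decays as if whatever carries the reaction were dying. The two rates in each run give a death rate, 0.343 min⁻¹ in larch and 0.0798 min⁻¹ in alder. The logarithmic fall so far plus late rate over death rate then gives 1.56 for larch and 1.93 for alder. These are readings and carry their scatter.

Taking the logarithm of this number as straight in temperature, I get 1.44 for violet and 2.13 for green. I call it the reach, the whole logarithmic fall of free monomer before the reaction dies; the fraction left at the end is exp(−reach). Read by itself, the reach puts green ahead, at 88.1% against 76.3%, so I test it against the clock. The same straight line gives a death rate of 0.0411 min⁻¹ for green and 0.584 min⁻¹ for violet. In 12 min, green then has 0.493 death times, fewer than the 7.01 of violet. One number is not enough. Multiplying each reach by the part of the decay already run, which is one minus exp(−death times), and taking chains as the charge minus free monomer, I reckon green at 56.3% and violet at 76.4%.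

The forecast says violet, with green 52% (46% to 59%) and violet 57% (46% to 70%), holding that “violet reaches equilibrium at about 57%”. My violet stands above that range.

The flasks give green 53.9% and violet 77.9%, so violet finishes higher.

    free monomer + initiator → living end + monomer in chains (k = 0.0330 M⁻¹ s⁻¹, Ea = 58.0 kJ mol⁻¹)
    free monomer + living end → monomer in chains + living end, rate k2*[living end]*[free monomer] (k = 0.520 M⁻¹ s⁻¹, Ea = 45.0 kJ mol⁻¹)
    living end + transfer agent → dead chain (kL = 0.00290 M⁻¹ s⁻¹, Ea = 59.0 kJ mol⁻¹)
    monomer in chains + initiator ⇌ isomer of the product + initiator, rate k4*[initiator]*[monomer in chains] forward; the back reaction follows from the equilibrium constant (K = 1.90, k = 0.0330 M⁻¹ s⁻¹, Ea = 67.0 kJ mol⁻¹, ΔH = −65.0 kJ mol⁻¹)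
    crystals ⇌ monomer in chains, rate k5*(cs5 - [monomer in chains]) while solid is left; crystals form when [monomer in chains] > cs5 (solubility = 10.0 mM, k = 0.270 s⁻¹)
    (constants at 20 °C)

Violet's free monomer stands at 22.1% after 12.0 min and at 22.0% after 120 min, and its reach of 1.44 gave 23.7%. This stop is no equilibrium: without the passing of living end and transfer agent into dead chain, violet reaches >99.9% of monomer in chains. Taking reach as proportional to initiator, a neighbour of violet with 0.0065 M of initiator has a reach of 3.61, hence 97.3% in chains. It gives 97.8%.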